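**Assumption:** Triquetrumone A as drawn has no stereocentres, so nothing needs enantiocontrol.

## Retrosynthetic overview
1. Target (13) ⇒ radical [3+2] annulation of 2-hydroxy-3-prenyl-1,4-benzoquinone (12) onto C3 of an angular pyranochromone bearing a 2-SMe leaving group (7). The C–C bond forms by radical–radical coupling; O–C2 closure and loss of MeSH then give the benzofuran.
2. 7 ⇐ prenal chromene annulation of 5,7-dihydroxy-6-methyl-2-(methylthio)chromone (5).
3. 5 ⇐ CS2/MeI ketene-dithioacetal formation and cyclisation of 2′,4′,6′-trihydroxy-3′-methylacetophenone (4).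
4. 4 ⇐ [3+3] benzannulation of acetylacetone bis-silyl dienol ether (2) with methylmalonyl dichloride (3).
5. 12 ⇐ C-prenylation of 2-hydroxy-1,4-benzoquinone (10), which comes from benzoquinone (8) by Thiele–Winter acetoxylation.
Rings form in this order: aromatic ring D, then the pyranone, then the dimethylpyran. The furan is closed in the key step, with the ring A quinone already in place.

## Route

**Step 1**
Reactants: 1 (acetylacetone)
Product: 2 (2,4-bis(trimethylsilyloxy)penta-1,3-diene)
Conditions: (i) Et3N, TMSCl, Et2O, rt; (ii) LDA, THF, –78 °C, then TMSCl
Reagents that add atoms: chlorotrimethylsilane, C[Si](C)(C)Cl (×2)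
Why: Double enolisation and O-silylation give a 1,3-C,C-dinucleophile (Chan/Brownbridge bis-silyl enol ether); no stereocentre.

**Step 2**
Reactants: 2 + 3 (2-methylmalonyl dichloride)
Product: 4 (1-(2,4,6-trihydroxy-3-methylphenyl)ethan-1-one)
Conditions: TMSOTf (10 mol %), CH2Cl2, –78 → 20 °C; then aq. HCl, THF
Reagents that add atoms: none
Why: Proposed new method: the terminal silyl enol ether carbon C-acylates one COCl (Mukaiyama-type), and the central carbon acylates the second COCl in a 6-membered ring closure. The resulting cyclohexane-1,3,5-trione tautomerises to the phloroglucinol, with the methyl placed between two OH groups and the acetyl on the carbon from the diketone. The closest known chemistry is Chan [3+3] cyclisation of 1,3-bis(silyl enol ethers) with 1,3-dielectrophiles; no stereocentre.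

**Step 3**
Reactants: 4
Product: 5 (5,7-dihydroxy-6-methyl-2-(methylsulfanyl)-4H-chromen-4-one)
Conditions: (i) NaH (5 equiv), CS2, DMF, 0 °C → rt; (ii) MeI (2.1 equiv), –20 °C; (iii) p-TsOH, PhMe, 80 °C
Reagents that add atoms: carbon disulfide, S=C=S; iodomethane, CI
Why: Ketene dithioacetal formation (CS2/MeI, Junjappa–Ila type) is followed by acid-promoted intramolecular addition–elimination of the ortho-OH with loss of MeSH, giving the 2-SMe chromone. Closure is expected at the OH flanked by H rather than by CH3, which sets the 5-OH/6-Me pattern of the target. No stereocentre.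

**Step 4**
Reactants: 5 + 6 (prenal, 3-methylbut-2-enal)
Product: 7 (5-hydroxy-6-methyl-2-(methylsulfanyl)chromone with an angular 2,2-dimethyl-2H-pyran fused at C7–C8, O on C7)
Conditions: pyridine, 130 °C, sealed tube, 12 h
Reagents that add atoms: none
Why: Phenol–enal condensation followed by 6π-oxa-electrocyclisation (chromene synthesis). Only 7-OH has a free ortho C–H (C8); the 5-OH is chelated and both its ortho positions are blocked, so the angular chromene forms regioselectively. No stereocentre.

**Step 5**
Reactants: 8 (p-benzoquinone)
Product: 9 (1,2,4-triacetoxybenzene)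
Conditions: Ac2O, cat. H2SO4, 0 → 25 °C
Reagents that add atoms: acetic anhydride, CC(=O)OC(C)=O
Why: Thiele–Winter acetoxylation (conjugate addition of acetate, then aromatisation); no stereocentre.

**Step 6**
Reactants: 9
Product: 10 (2-hydroxy-1,4-benzoquinone)
Conditions: (i) 3 M HCl, MeOH, reflux, N2; (ii) Ag2O, Et2O, rt
Reagents that add atoms: none
Why: Acid deacetylation gives hydroxyquinol, which Ag2O oxidises to the hydroxyquinone; no stereocentre.

**Step 7**
Reactants: 10 + 11 (prenyl bromide, 1-bromo-3-methylbut-2-ene)
Product: 12 (2-hydroxy-3-(3-methylbut-2-en-1-yl)-1,4-benzoquinone)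
Conditions: NaOH (1 equiv), H2O; then prenyl bromide, 40 °C; acidify
Reagents that add atoms: none beyond 11
Why: C-alkylation of the hydroxyquinone anion at the carbon between C–OH and C=O (lapachol-type C-prenylation), favoured in water; no stereocentre.

**Step 8**
Reactants: 7 + 12
Product: 13 (Triquetrumone A)
Conditions: blue LEDs (450 nm), MeCN, 25 °C, N2, 24 h; then TsOH (10 mol %), 50 °C
Reagents that add atoms: none (MeSH is lost)
Why: Proposed new method: excited hydroxyquinone 12 takes an electron from the push–pull enol thioether C2=C3 of 7, and the radical cation (spin at C3) couples with the semiquinone (spin at C5) to form the C3–C5 bond. This is the closest known reaction type to photochemical quinone–alkene [3+2] dihydrobenzofuran formation, and the Nenitzescu-type annulation follows the same topology. C5 is the β-carbon of the more electrophilic C3 carbonyl; the C6=O is a vinylogous acid, so the furan oxygen ends up next to the prenyl group. Tautomerisation gives the hydroquinone, whose O–H adds to the thionium at C2. Loss of MeSH and H+ then aromatises the benzofuran and regenerates the C2=C3 bond, forming the [2,3-b]-fused tetracycle. The oxidation level balances without an external oxidant, and there is no stereocentre.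

## Compound list
1 | acetylacetone | CC(=O)CC(C)=O | starting material
2 | 2,4-bis(trimethylsilyloxy)penta-1,3-diene | C=C(O[Si](C)(C)C)C=C(C)O[Si](C)(C)C | intermediate
3 | 2-methylmalonyl dichloride | CC(C(=O)Cl)C(=O)Cl | starting material
4 | 1-(2,4,6-trihydroxy-3-methylphenyl)ethanone | CC(=O)c1c(O)cc(O)c(C)c1O | intermediate
5 | 5,7-dihydroxy-6-methyl-2-(methylsulfanyl)chromen-4-one | CSC1=CC(=O)c2c(O)c(C)c(O)cc2O1 | intermediate
6 | prenal (3-methylbut-2-enal) | CC(C)=CC=O | starting material
7 | 5-hydroxy-6-methyl-2-(methylsulfanyl)-angular 2,2-dimethylpyrano-chromone | CSC1=CC(=O)c2c(O)c(C)c3OC(C)(C)C=Cc3c2O1 | intermediate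
8 | p-benzoquinone | O=C1C=CC(=O)C=C1 | starting material
9 | 1,2,4-triacetoxybenzene | CC(=O)Oc1ccc(OC(C)=O)c(OC(C)=O)c1 | intermediate
10 | 2-hydroxy-1,4-benzoquinone | O=C1C=CC(=O)C(O)=C1 | intermediate
11 | prenyl bromide | CC(C)=CCBr | starting material
12 | 2-hydroxy-3-prenyl-1,4-benzoquinone | O=C1C=CC(=O)C(O)=C1CC=C(C)C | intermediate
13 | Triquetrumone A | CC(C)=CCc1c(O)c(O)cc2c1oc1oc3c4c(c(C)c(O)c3c(=O)c12)OC(C)(C)C=C4 | target

## Totals
Total steps: 8. Longest linear sequence: 5 (1 → 2 → 4 → 5 → 7 → 13). The ring A branch is 4 steps (8 → 9 → 10 → 12 → 13).

## Three steps most likely to fail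
1. **Step 8 (photochemical radical [3+2]).** The push–pull enol thioether is hard to oxidise, and the quinone may dimerise or degrade.
   Fallback: switch to a polar cross-coupling. Iodinate 7 at C3 (NIS), Suzuki-couple with a protected 2-hydroxy-3-prenyl-4,5-dihydroxyphenylboronate, then close the furan by acid-promoted addition–elimination with loss of MeSH.
2. **Step 3 (CS2/MeI on the free polyphenol).** Possible O-methylation or the wrong ring-closure regiochemistry.
   Fallback: form the 2-unsubstituted chromone from 4 with DMF-DMA (enaminone, then acid cyclisation). Then run the quinone annulation as an oxidative radical coupling (Ag2O) followed by DDQ aromatisation, so no thio leaving group is needed.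
3. **Step 2 (new [3+3] benzannulation).** The ring closure may be low-yielding or give O-acylation.
   Fallback: build the ring stepwise in a polyketide-type sequence. C-acylate the acetylacetone dianion with CDI-activated 2-methylmalonic acid monomethyl ester, then do a NaOMe Claisen cyclisation and aromatisation.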